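**Retrosynthetic overview**

1. Quinone locants: C-1(=O), C-2(OH), C-3(henicosyl), C-4(=O), C-5(OMe), C-6(H). The C-2 hydroxyl is freed last from an O–Si(i-Pr)3 ether (step 5); the C-1 carbonyl is put in by para-oxidation of phenol 12, whose OH sits on C-4 (step 4).
2. Key disconnection (step 3): the ring of 12 is cut into a two-carbon half C-2/C-3 (silyl ynol ether 4) and a four-carbon half C-4/C-5/C-6/C-1 (diazo ketone 7). Bonds C-1–C-2 and C-3–C-4 form together in a ketene–alkyne [2+2] cycloaddition; the same operation completes the ring (1,2-shift of C-6 to C-1, 4-electron ring opening, 6-electron closure C-4–C-5).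
3. Enabling feature: the adjacent ring atoms C-2 (oxygen-bearing) and C-3 (alkyl-bearing) are the two carbons of a polarised oxy-alkyne. C-4 is a carbonyl carbon flanked by C-3 and the enol-ether carbon C-5, i.e. the C=O carbon of a 4-methoxyvinylketene. C-1 carries only H in 12 and lies para to the phenolic C-4, so it can be oxidised afterwards.
4. Building blocks: 4 from methyl docosanoate by ester homologation stopped at the ynolate (step 1); 7 from (E)-4-methoxybut-3-en-2-one by diazo transfer (step 2).
5. Ring order: a temporary four-membered ring (cyclobutenone 9), then the only lasting ring, the six-membered carbocycle, both within step 3.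

Key step: step 3

Remark: the quinone locants above are used for all precursors; the target has no stereocentre, 9 and 11 are racemic transients, and crude 6 is carried on without purification.

**Route**

Step 1
Reactants: 1 methyl docosanoate
Product: 4 1-(triisopropylsilyloxy)tricos-1-yne, via dibromo enolate 2 (not isolated), via lithium ynolate 3 (not isolated)
Conditions: CH2Br2, preformed LiTMP (lithium 2,2,6,6-tetramethylpiperidide, 2.2 equiv), THF, −78 °C (ester added as a THF solution); n-BuLi, −78 → 20 °C; i-Pr3SiOTf, −78 → 0 °C
Reagents that add atoms: dibromomethane BrCBr (supplies C-2 of the alkyne, the later ring carbon C-3); triisopropylsilyl trifluoromethanesulfonate CC(C)[Si](C(C)C)(C(C)C)OS(=O)(=O)C(F)(F)F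
Why: Kowalski ester homologation stopped at the ynolate: acylation of LiCHBr2, bromine–lithium exchange and 1,2-shift of the henicosyl group should give lithium ynolate 3, which the bulky silyl triflate should trap on oxygen rather than on carbon.

Step 2
Reactants: 5 (E)-4-methoxybut-3-en-2-one
Product: 7 (E)-1-diazo-4-methoxybut-3-en-2-one, via trifluoroacetyl diketone 6 (not isolated)
Conditions: LiN(SiMe3)2, THF, −78 °C; CF3CO2CH2CF3; aqueous work-up, crude 6 taken on; MeSO2N3, Et3N, H2O, MeCN, 20 °C
Reagents that add atoms: methanesulfonyl azide CS(=O)(=O)N=[N+]=[N-] (the two diazo nitrogens); 2,2,2-trifluoroethyl trifluoroacetate O=C(OCC(F)(F)F)C(F)(F)F (trifluoroacetyl group of 6 only, lost again)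
Why: Detrifluoroacetylative diazo transfer (Claisen trifluoroacetylation of the kinetic methyl enolate, then Regitz-type diazo transfer with loss of the trifluoroacetyl group) should give the α-diazo enone without touching the base-sensitive β-methoxy enone.

Step 3
Reactants: 7 (E)-1-diazo-4-methoxybut-3-en-2-one; 4 1-(triisopropylsilyloxy)tricos-1-yne
Product: 12 2-henicosyl-6-methoxy-3-(triisopropylsilyloxy)phenol, via vinylketene 8 (not isolated), via vinylcyclobutenone 9 (not isolated), via dienylketene 10 (not isolated), via cyclohexadienone 11 (not isolated)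
Conditions: hν (254 nm, low-pressure Hg lamps, Vycor), degassed ClCH2CH2Cl, 25 °C; then 80 °C
Reagents that add atoms: none
Why: Irradiation should trigger a photochemical Wolff rearrangement of 7 (loss of N2, 1,2-shift of the methoxyvinyl group) to vinylketene 8, which the electron-rich alkyne 4 traps in a regiospecific [2+2] cycloaddition that forms in one event the bond from the ketene carbonyl carbon (later C-4) to the alkyl-bearing alkyne carbon (C-3) and the bond from the ketene α-carbon (later C-1) to the silyloxy-bearing alkyne carbon (C-2). The 4-vinylcyclobutenone 9 then opens by 4-electron electrocyclic ring opening (under the light or on warming) to dienylketene 10, which closes by 6-electron disrotatory electrocyclisation (C-4 to C-5) to dienone 11 and tautomerises to phenol 12. The closest known reaction type is the Danheiser benzannulation in its photochemical diazo ketone variant with trialkylsilyloxyalkynes. Ring closures: the temporary four-membered ring by ketene–alkyne [2+2] cycloaddition, the six-membered ring by 6π electrocyclisation; no stereocentre survives, since the sp3 carbons of 9 and 11 are lost on ring opening and tautomerisation. The step needs complete regiocontrol in the [2+2] event, secured by the polarisation of the ynol ether (its nucleophilic alkyl-bearing carbon attacks the electrophilic ketene carbonyl carbon), and it needs the methoxyvinyl group cis to the ketene unit in 10, which the reversible cyclobutenone ring opening can supply.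

Step 4
Reactants: 12 2-henicosyl-6-methoxy-3-(triisopropylsilyloxy)phenol
Product: 13 3-henicosyl-5-methoxy-2-(triisopropylsilyloxy)cyclohexa-2,5-diene-1,4-dione
Conditions: O2 (1 atm), cat. Co(salen) (C16H14CoN2O2, divalent cobalt), DMF/THF, 25 °C
Reagents that add atoms: dioxygen O=O
Why: Cobalt–salen catalysed autoxidation of a phenol whose two ortho positions are blocked (alkyl, OMe) should oxygenate only the free para carbon (C-1) and give the p-quinone after loss of water.

Step 5
Reactants: 13 3-henicosyl-5-methoxy-2-(triisopropylsilyloxy)cyclohexa-2,5-diene-1,4-dione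
Product: 14 3-henicosyl-2-hydroxy-5-methoxycyclohexa-2,5-diene-1,4-dione (CNP0317656.0)
Conditions: HF (48% aq.), MeCN/THF, 0 → 20 °C
Reagents that add atoms: none
Why: Fluoride/acid desilylation: the silyl ether of a 2-hydroxyquinone is a vinylogous silyl ester and should cleave far faster than the methyl vinylogous ester at C-5, which is left intact.

**Compound list**

1 | methyl docosanoate | CCCCCCCCCCCCCCCCCCCCCC(=O)OC | starting material
2 | lithium 1,1-dibromotricos-1-en-2-olate | CCCCCCCCCCCCCCCCCCCCCC(O[Li])=C(Br)Br | intermediate
3 | lithium tricos-1-yn-1-olate | CCCCCCCCCCCCCCCCCCCCCC#CO[Li] | intermediate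
4 | 1-(triisopropylsilyloxy)tricos-1-yne | CCCCCCCCCCCCCCCCCCCCCC#CO[Si](C(C)C)(C(C)C)C(C)C | intermediate
5 | (E)-4-methoxybut-3-en-2-one | CO/C=C/C(C)=O | starting material
6 | (E)-1,1,1-trifluoro-6-methoxyhex-5-ene-2,4-dione | CO/C=C/C(=O)CC(=O)C(F)(F)F | intermediate
7 | (E)-1-diazo-4-methoxybut-3-en-2-one | CO/C=C/C(=O)C=[N+]=[N-] | intermediate
8 | (E)-4-methoxybuta-1,3-dien-1-one | CO/C=C/C=C=O | intermediate
9 | 2-henicosyl-4-[(E)-2-methoxyethenyl]-3-(triisopropylsilyloxy)cyclobut-2-en-1-one (racemic) | CCCCCCCCCCCCCCCCCCCCCC1=C(O[Si](C(C)C)(C(C)C)C(C)C)C(/C=C/OC)C1=O | intermediate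
10 | (3E,5E)-2-henicosyl-6-methoxy-3-(triisopropylsilyloxy)hexa-1,3,5-trien-1-one | CCCCCCCCCCCCCCCCCCCCCC(=C=O)/C(O[Si](C(C)C)(C(C)C)C(C)C)=C\C=C\OC | intermediate
11 | 2-henicosyl-6-methoxy-3-(triisopropylsilyloxy)cyclohexa-2,4-dien-1-one (racemic) | CCCCCCCCCCCCCCCCCCCCCC1=C(O[Si](C(C)C)(C(C)C)C(C)C)C=CC(OC)C1=O | intermediate
12 | 2-henicosyl-6-methoxy-3-(triisopropylsilyloxy)phenol | CCCCCCCCCCCCCCCCCCCCCc1c(O[Si](C(C)C)(C(C)C)C(C)C)ccc(OC)c1O | intermediate
13 | 3-henicosyl-5-methoxy-2-(triisopropylsilyloxy)cyclohexa-2,5-diene-1,4-dione | CCCCCCCCCCCCCCCCCCCCCC1=C(O[Si](C(C)C)(C(C)C)C(C)C)C(=O)C=C(OC)C1=O | intermediate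
14 | 3-henicosyl-2-hydroxy-5-methoxycyclohexa-2,5-diene-1,4-dione | CCCCCCCCCCCCCCCCCCCCCC1=C(O)C(=O)C=C(OC)C1=O | target

**Summary**

Total step count: 5.
Longest linear sequence: 4 steps (1 → 4 → 12 → 13 → 14, or equally 5 → 7 → 12 → 13 → 14).

**Steps most likely to fail**

Step 3. Photochemical side paths may drain the cascade: dimerisation or photodegradation of the vinylketene, secondary photolysis of the cyclobutenone or the phenol, or incomplete thermal ring opening and closure. The fallback is a classical arene route that sets out from 1 and comes back at 14. Saponification of 1 (LiOH, THF/H2O, 60 °C) should give docosanoic acid F1. Its bromodecarboxylation (Hunsdiecker reaction in the Cristol–Firth form, HgO, Br2, CCl4, reflux) should give 1-bromohenicosane F2. Commercial 1,2,4,5-tetramethoxybenzene (COc1cc(OC)c(OC)cc1OC) is lithiated between two methoxy groups (n-BuLi, THF, 0 °C) to 2,3,5,6-tetramethoxyphenyllithium F3, which is alkylated with F2 (THF/DMPU, 0 → 20 °C) to 3-henicosyl-1,2,4,5-tetramethoxybenzene F4. Oxidative demethylation with (NH4)2Ce(NO3)6 (tetravalent cerium, MeCN/H2O, 0 °C) should give 3-henicosyl-2,5-dimethoxycyclohexa-2,5-diene-1,4-dione F5; either para-dimethoxy pair leads to the same quinone. Acid hydrolysis (70% HClO4, dioxane, 20 °C) is expected to cleave the sterically compressed, less conjugated methoxy group next to the alkyl chain and so to give 14; this regioselectivity is the weak point of the fallback and would have to be confirmed.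

Step 1. The waxy ester may crystallise from THF at −78 °C, so that acylation of the short-lived LiCHBr2 stays incomplete; the carbenoid rearrangement and O- versus C-silylation are further weak points. The fallback makes the ynolate by oxidation of an acetylide; it sets out from 1 and comes back at 4. Reduction of 1 (LiAlH4, THF, reflux) should give docosan-1-ol F6, and oxidation (Dess–Martin periodinane, CH2Cl2, 20 °C) docosanal F7. Seyferth–Gilbert homologation with the Ohira–Bestmann reagent (dimethyl (1-diazo-2-oxopropyl)phosphonate, K2CO3, MeOH/THF, 20 °C) should give tricos-1-yne F8. Deprotonation (n-BuLi, THF, 0 °C) gives lithium tricos-1-yn-1-ide F9. Oxygen transfer from t-BuOOLi (from t-BuOOH and LiN(SiMe3)2, −78 → 0 °C) should give ynolate 3, which is silylated with i-Pr3SiOTf as in step 1 to give 4.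

Step 4. Phenoxyl radicals may couple (C–C or C–O dimerisation) or be over-oxidised, and the catalyst may be deactivated in the presence of the poorly soluble lipid. The fallback deprotects first and then uses a stoichiometric radical oxidant; it sets out from 12 and comes back at 14. Desilylation of 12 (n-Bu4NF, AcOH, THF, 0 °C) should give 2-henicosyl-4-methoxybenzene-1,3-diol F10. Teuber oxidation with Fremy's salt, (KSO3)2NO (KH2PO4 buffer, CH2Cl2/H2O, n-Bu4NHSO4, 20 °C), should oxygenate the only activated free position, C-1 (para to the C-4 hydroxyl, ortho to the C-2 hydroxyl), and give 14 directly; whichever quinone forms first is a tautomer of the 2-hydroxy-1,4-quinone.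

Further compounds
F1 | step 3 | docosanoic acid | CCCCCCCCCCCCCCCCCCCCCC(=O)O
F2 | step 3 | 1-bromohenicosane | CCCCCCCCCCCCCCCCCCCCCBr
F3 | step 3 | 2,3,5,6-tetramethoxyphenyllithium | [Li]c1c(OC)c(OC)cc(OC)c1OC
F4 | step 3 | 3-henicosyl-1,2,4,5-tetramethoxybenzene | CCCCCCCCCCCCCCCCCCCCCc1c(OC)c(OC)cc(OC)c1OC
F5 | step 3 | 3-henicosyl-2,5-dimethoxycyclohexa-2,5-diene-1,4-dione | CCCCCCCCCCCCCCCCCCCCCC1=C(OC)C(=O)C=C(OC)C1=O
F6 | step 1 | docosan-1-ol | CCCCCCCCCCCCCCCCCCCCCCO
F7 | step 1 | docosanal | CCCCCCCCCCCCCCCCCCCCCC=O
F8 | step 1 | tricos-1-yne | CCCCCCCCCCCCCCCCCCCCCC#C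
F9 | step 1 | lithium tricos-1-yn-1-ide | CCCCCCCCCCCCCCCCCCCCCC#C[Li]
F10 | step 4 | 2-henicosyl-4-methoxybenzene-1,3-diol | CCCCCCCCCCCCCCCCCCCCCc1c(O)ccc(OC)c1O
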